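**Retrosynthetic overview**
Ring locants (elemane-type): C10 (quaternary, Me and vinyl), C9 (CH2), C8 (O-ester), C7 (acrylic acid), C6 (OH), C5 (3-hydroxyprop-1-en-2-yl); there is one ring, formed once and late.
Target ⇐ global deprotection ⇐ C8–O ester bond to fragment D (Roche-ester acid); the axial C6 carbinol ⇐ C6 ketone.
Cyclohexane ring ⇐ intramolecular aldol (C7–C8) of an acyclic 1,5-keto-aldehyde.
C6–C7 ⇐ palladium-catalysed acyl fluoride/allylboronate cross-coupling of the C5/C10 acid with fragment C (2-(tert-butoxycarbonyl)allyl boronate).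
C5–C10 (both stereocentres) ⇐ enantioselective Ireland–Claisen rearrangement of the ester of fragment A (allylic alcohol by Zr-catalysed carboalumination) and fragment B (3-(silyloxymethyl)but-3-enoic acid).

Assumption: the target is the open γ-hydroxy acid as drawn (not its 6,12-lactone), and the (R,R)-boron reagent of step 6 is assumed to give the sense of induction leading to 13 (the (S,S)-reagent is used if the first run shows the opposite).

Step 1
Reactants: 1 but-3-yn-1-ol
Product: 2 1-[(but-3-yn-1-yloxy)methyl]-4-methoxybenzene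
Conditions: NaH, 4-methoxybenzyl chloride, Bu4NI (cat.), THF, 0 °C → rt
Reagents that add atoms: 4-methoxybenzyl chloride, COc1ccc(CCl)cc1
Why: Williamson etherification; the alkoxide forms in preference to the acetylide and is benzylated, and no stereocentre is involved.

Step 2
Reactants: 2 1-[(but-3-yn-1-yloxy)methyl]-4-methoxybenzene
Product: 5 (2E)-5-[(4-methoxybenzyl)oxy]-3-methylpent-2-en-1-ol, via alkenyldimethylalane 3 (not isolated), via lithium alkenylalanate 4 (not isolated)
Conditions: Me3Al, bis(cyclopentadienyl)zirconium dichloride (Cp2ZrCl2, 20 mol %), CH2Cl2, 0 °C → rt; then n-BuLi, THF, −78 °C; (CH2O)n, → rt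
Reagents that add atoms: trimethylaluminium, C[Al](C)C; paraformaldehyde (as formaldehyde), C=O
Why: Negishi zirconium-catalysed syn-methylalumination puts Me and Al cis on the terminal alkyne, and the alanate transfers the alkenyl group to formaldehyde with retention, fixing the (E)-trisubstituted alkene.

Step 3
Reactants: 6 2-methylprop-2-en-1-ol
Product: 8 3-(hydroxymethyl)but-3-enoic acid, via dilithio dianion 7 (not isolated)
Conditions: n-BuLi (2.2 equiv), TMEDA, Et2O, 0 °C → rt; CO2, −78 °C; 1 M HCl to pH 3, 0 °C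
Reagents that add atoms: carbon dioxide, O=C=O
Why: Double deprotonation (O–H then allylic C–H) gives an allyl anion with two equivalent CH2 termini, so organolithium carboxylation gives a single β,γ-unsaturated acid.

Step 4
Reactants: 8 3-(hydroxymethyl)but-3-enoic acid
Product: 10 3-({[tert-butyl(dimethyl)silyl]oxy}methyl)but-3-enoic acid, via bis-silyl ester 9 (not isolated)
Conditions: TBSCl (2.3 equiv), imidazole, DMF, rt; then MeOH, K2CO3 (5 mol %), 0 °C
Reagents that add atoms: tert-butyldimethylsilyl chloride, CC(C)(C)[Si](C)(C)Cl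
Why: Silylation of both OH groups followed by selective methanolysis of the much more labile silyl ester (standard protection), done at once so the hydroxy acid cannot lactonise.

Step 5
Reactants: 5 (2E)-5-[(4-methoxybenzyl)oxy]-3-methylpent-2-en-1-ol; 10 3-({[tert-butyl(dimethyl)silyl]oxy}methyl)but-3-enoic acid
Product: 11 (2E)-5-[(4-methoxybenzyl)oxy]-3-methylpent-2-en-1-yl 3-({[tert-butyl(dimethyl)silyl]oxy}methyl)but-3-enoate
Conditions: EDC·HCl, DMAP (10 mol %), CH2Cl2, 0 °C → rt
Reagents that add atoms: none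
Why: Carbodiimide (Steglich) esterification at 0 °C joins fragments A and B without moving the β,γ-double bond into conjugation.

Step 6
Reactants: 11 (2E)-5-[(4-methoxybenzyl)oxy]-3-methylpent-2-en-1-yl 3-({[tert-butyl(dimethyl)silyl]oxy}methyl)but-3-enoate
Product: 13 (2R,3S)-2-(3-{[tert-butyl(dimethyl)silyl]oxy}prop-1-en-2-yl)-3-ethenyl-5-[(4-methoxybenzyl)oxy]-3-methylpentanoic acid, via boron ketene acetal 12 (not isolated)
Conditions: (4R,5R)-2-bromo-1,3-bis{[3,5-bis(trifluoromethyl)phenyl]sulfonyl}-4,5-diphenyl-1,3,2-diazaborolidine (1.2 equiv), Et3N, toluene–hexane, −78 °C; then −20 → 4 °C; aqueous work-up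
Reagents that add atoms: none
Why: Enantioselective Ireland–Claisen rearrangement: soft enolisation gives the boron ketene acetal with the C5 side chain cis to the allyloxy oxygen, which rearranges through a chair with the (E)-alkene (C9 chain equatorial, methyl axial), so C5 and C10 form together as 2R,3S, the C2-symmetric sulfonamide ligand on boron choosing the enantioface.

Step 7
Reactants: 14 2-(bromomethyl)prop-2-enoic acid
Product: 15 tert-butyl 2-(bromomethyl)prop-2-enoate
Conditions: isobutene, H2SO4 (cat.), CH2Cl2, sealed tube, rt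
Reagents that add atoms: isobutene (2-methylpropene), CC(C)=C
Why: Acid-catalysed addition of the carboxylic acid to isobutene (tert-butyl ester formation); the bulky ester later blocks lactonisation of the C6 and C8 oxygens onto C12.

Step 8
Reactants: 15 tert-butyl 2-(bromomethyl)prop-2-enoate
Product: 16 tert-butyl 2-[(4,4,5,5-tetramethyl-1,3,2-dioxaborolan-2-yl)methyl]prop-2-enoate
Conditions: B2pin2, CuCl (10 mol %), KOAc, DMF, rt
Reagents that add atoms: bis(pinacolato)diboron, CC1(C)OB(OC1(C)C)B1OC(C)(C)C(C)(C)O1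
Why: Copper-catalysed allylic borylation; direct and allylic-transposed substitution give the same product because the two allyl CH2 termini are equivalent.

Step 9
Reactants: 13 (2R,3S)-2-(3-{[tert-butyl(dimethyl)silyl]oxy}prop-1-en-2-yl)-3-ethenyl-5-[(4-methoxybenzyl)oxy]-3-methylpentanoic acid; 16 tert-butyl 2-[(4,4,5,5-tetramethyl-1,3,2-dioxaborolan-2-yl)methyl]prop-2-enoate
Product: 18 tert-butyl (5R,6S)-5-(3-{[tert-butyl(dimethyl)silyl]oxy}prop-1-en-2-yl)-6-ethenyl-8-[(4-methoxybenzyl)oxy]-6-methyl-2-methylidene-4-oxooctanoate, via acyl fluoride 17 (not isolated)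
Conditions: cyanuric fluoride, pyridine, CH2Cl2, −10 → 0 °C, filter; then 16, Pd(OAc)2 (5 mol %), PCy3 (12 mol %), toluene, 45 °C
Reagents that add atoms: none
Why: Proposed new method: palladium-catalysed acyl fluoride–allylboronate ketone synthesis, in which zerovalent palladium inserts into the C(acyl)–F bond of 17, the divalent acylpalladium fluoride transmetalates with the allyl–B(pin) of 16 through a closed six-membered transition state driven by B–F bond formation (no base, so the C5 stereocentre next to the carbonyl is kept), the equivalent CH2 termini of the 2-carboalkoxyallyl group make α- and γ-transfer converge, and reductive elimination forms C6–C7, while the electron-poor allylboronate does not add to the product ketone at 45 °C; the closest known reactions are the palladium-catalysed acid chloride–allylstannane ketone synthesis (Stille acylation) and palladium- or nickel-catalysed couplings of acyl fluorides with arylboron and organozinc reagents.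

Step 10
Reactants: 18 tert-butyl (5R,6S)-5-(3-{[tert-butyl(dimethyl)silyl]oxy}prop-1-en-2-yl)-6-ethenyl-8-[(4-methoxybenzyl)oxy]-6-methyl-2-methylidene-4-oxooctanoate
Product: 19 tert-butyl (5R,6S)-5-(3-{[tert-butyl(dimethyl)silyl]oxy}prop-1-en-2-yl)-6-ethenyl-8-hydroxy-6-methyl-2-methylidene-4-oxooctanoate
Conditions: DDQ, CH2Cl2–pH 7 phosphate buffer (10:1), 0 °C
Reagents that add atoms: none
Why: Oxidative cleavage of the 4-methoxybenzyl ether by DDQ under neutral buffer leaves the silyl ether, alkenes and the β,γ-unsaturated ketone untouched.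

Step 11
Reactants: 19 tert-butyl (5R,6S)-5-(3-{[tert-butyl(dimethyl)silyl]oxy}prop-1-en-2-yl)-6-ethenyl-8-hydroxy-6-methyl-2-methylidene-4-oxooctanoate
Product: 20 tert-butyl (5R,6S)-5-(3-{[tert-butyl(dimethyl)silyl]oxy}prop-1-en-2-yl)-6-ethenyl-6-methyl-2-methylidene-4,8-dioxooctanoate
Conditions: TEMPO (10 mol %), PhI(OAc)2, CH2Cl2, rt
Reagents that add atoms: none
Why: Oxoammonium (TEMPO) oxidation is selective for the primary alcohol and free of base, so neither C5 nor the deconjugated alkenes are disturbed.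

Step 12
Reactants: 20 tert-butyl (5R,6S)-5-(3-{[tert-butyl(dimethyl)silyl]oxy}prop-1-en-2-yl)-6-ethenyl-6-methyl-2-methylidene-4,8-dioxooctanoate
Product: 21 tert-butyl 2-[(1R,3R,4S,6S)-3-(3-{[tert-butyl(dimethyl)silyl]oxy}prop-1-en-2-yl)-4-ethenyl-6-hydroxy-4-methyl-2-oxocyclohexyl]prop-2-enoate
Conditions: DBU (0.2 equiv), MeCN (0.01 M), −20 → 0 °C; AcOH quench
Reagents that add atoms: none
Why: Intramolecular aldol addition of a 1,5-keto-aldehyde (ketone enolate at the less hindered C7 onto the C8 aldehyde) under reversible catalytic-base conditions, so C7 and C8 settle as the all-equatorial ketol (C8–OH equatorial to avoid the syn-axial C10 methyl, C7 side chain equatorial) with C5 kept, and the equatorial C8–O is poorly aligned for E1cB loss so the ketol is not dehydrated.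

Step 13
Reactants: 21 tert-butyl 2-[(1R,3R,4S,6S)-3-(3-{[tert-butyl(dimethyl)silyl]oxy}prop-1-en-2-yl)-4-ethenyl-6-hydroxy-4-methyl-2-oxocyclohexyl]prop-2-enoate
Product: 22 tert-butyl 2-[(1R,2S,3R,4S,6S)-3-(3-{[tert-butyl(dimethyl)silyl]oxy}prop-1-en-2-yl)-4-ethenyl-2,6-dihydroxy-4-methylcyclohexyl]prop-2-enoate
Conditions: LiAlH(OtBu)3, THF, −40 → −10 °C; aq. KNaC4H4O6
Reagents that add atoms: none
Why: Hydride reduction under steric approach control: axial delivery to C6 is blocked by the syn-axial C10 methyl (as in 3,3,5-trimethylcyclohexanone), so the bulky alkoxyaluminium hydride enters equatorially and gives the axial C6 alcohol, while the tert-butyl acrylate is inert to this reagent and cannot lactonise.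

Step 14
Reactants: 23 methyl (2R)-3-hydroxy-2-methylpropanoate
Product: 24 methyl (2R)-3-{[tert-butyl(dimethyl)silyl]oxy}-2-methylpropanoate
Conditions: TBSCl, imidazole, DMF, 0 °C → rt
Reagents that add atoms: tert-butyldimethylsilyl chloride, CC(C)(C)[Si](C)(C)Cl
Why: Standard silylation of the primary alcohol; the stereocentre is not touched.

Step 15
Reactants: 24 methyl (2R)-3-{[tert-butyl(dimethyl)silyl]oxy}-2-methylpropanoate
Product: 25 (2R)-3-{[tert-butyl(dimethyl)silyl]oxy}-2-methylpropanoic acid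
Conditions: LiOH·H2O, THF–MeOH–H2O, 0 °C → rt; 1 M HCl to pH 4
Reagents that add atoms: lithium hydroxide, [Li+].[OH-]
Why: Saponification of the methyl ester at low temperature, which for this Roche-ester series proceeds without epimerisation or β-elimination.

Step 16
Reactants: 22 tert-butyl 2-[(1R,2S,3R,4S,6S)-3-(3-{[tert-butyl(dimethyl)silyl]oxy}prop-1-en-2-yl)-4-ethenyl-2,6-dihydroxy-4-methylcyclohexyl]prop-2-enoate; 25 (2R)-3-{[tert-butyl(dimethyl)silyl]oxy}-2-methylpropanoic acid
Product: 27 tert-butyl 2-[(1S,2S,3R,4S,6S)-3-(3-{[tert-butyl(dimethyl)silyl]oxy}prop-1-en-2-yl)-6-{[(2R)-3-{[tert-butyl(dimethyl)silyl]oxy}-2-methylpropanoyl]oxy}-4-ethenyl-2-hydroxy-4-methylcyclohexyl]prop-2-enoate, via mixed anhydride 26 (not isolated)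
Conditions: 2,4,6-trichlorobenzoyl chloride, Et3N, THF, rt; then 22, DMAP, toluene, 0 °C → rt
Reagents that add atoms: none
Why: Yamaguchi esterification, site-selective for the equatorial C8 hydroxyl because the axial C6 hydroxyl is flanked by two branched carbons and is syn-axial to the C10 methyl, and the trans-1,3 (axial/equatorial) diol geometry prevents later acyl migration.

Step 17
Reactants: 27 tert-butyl 2-[(1S,2S,3R,4S,6S)-3-(3-{[tert-butyl(dimethyl)silyl]oxy}prop-1-en-2-yl)-6-{[(2R)-3-{[tert-butyl(dimethyl)silyl]oxy}-2-methylpropanoyl]oxy}-4-ethenyl-2-hydroxy-4-methylcyclohexyl]prop-2-enoate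
Product: 29 2-[(1S,2S,3R,4S,6S)-4-ethenyl-2-hydroxy-6-{[(2R)-3-hydroxy-2-methylpropanoyl]oxy}-3-(3-hydroxyprop-1-en-2-yl)-4-methylcyclohexyl]prop-2-enoic acid (CNP0462645.4), via bis-trimethylsilyl intermediate 28 (not isolated)
Conditions: TMSOTf, 2,6-lutidine, CH2Cl2, 0 °C; then HF·pyridine, pyridine, THF, 0 °C → rt; pH 6 phosphate buffer work-up, no acid, no heat
Reagents that add atoms: none
Why: Silyl-triflate-mediated tert-butyl ester cleavage (loss of isobutene to the trimethylsilyl ester while the C6 hydroxyl is masked in situ as its silyl ether and cannot lactonise) followed by fluoride desilylation of all four silyl groups; no stereocentre is touched.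

**Compound list**
1 | but-3-yn-1-ol | C#CCCO | starting material
2 | 1-[(but-3-yn-1-yloxy)methyl]-4-methoxybenzene | C#CCCOCc1ccc(OC)cc1 | intermediate
3 | [(1E)-4-[(4-methoxybenzyl)oxy]-2-methylbut-1-en-1-yl]dimethylalane | C[Al](C)/C=C(\C)CCOCc1ccc(OC)cc1 | intermediate
4 | lithium butyl[(1E)-4-[(4-methoxybenzyl)oxy]-2-methylbut-1-en-1-yl]dimethylalanate | [Li+].CCCC[Al-](C)(C)/C=C(\C)CCOCc1ccc(OC)cc1 | intermediate
5 | (2E)-5-[(4-methoxybenzyl)oxy]-3-methylpent-2-en-1-ol (fragment A) | OC/C=C(\C)CCOCc1ccc(OC)cc1 | intermediate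
6 | 2-methylprop-2-en-1-ol | C=C(C)CO | starting material
7 | lithium 2-(lithiomethyl)prop-2-en-1-olate (dianion of 6) | [Li]CC(=C)CO[Li] | intermediate
8 | 3-(hydroxymethyl)but-3-enoic acid | C=C(CO)CC(=O)O | intermediate
9 | tert-butyl(dimethyl)silyl 3-({[tert-butyl(dimethyl)silyl]oxy}methyl)but-3-enoate | C=C(CO[Si](C)(C)C(C)(C)C)CC(=O)O[Si](C)(C)C(C)(C)C | intermediate
10 | 3-({[tert-butyl(dimethyl)silyl]oxy}methyl)but-3-enoic acid (fragment B) | C=C(CO[Si](C)(C)C(C)(C)C)CC(=O)O | intermediate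
11 | (2E)-5-[(4-methoxybenzyl)oxy]-3-methylpent-2-en-1-yl 3-({[tert-butyl(dimethyl)silyl]oxy}methyl)but-3-enoate | C=C(CO[Si](C)(C)C(C)(C)C)CC(=O)OC/C=C(\C)CCOCc1ccc(OC)cc1 | intermediate
12 | O-boryl ketene acetal of 11, boron carrying the (4R,5R)-1,3-bis{[3,5-bis(trifluoromethyl)phenyl]sulfonyl}-4,5-diphenyl-1,3,2-diazaborolidine ring, C5 side chain cis to the allyloxy oxygen | C=C(CO[Si](C)(C)C(C)(C)C)/C=C(/OB1N(S(=O)(=O)c2cc(C(F)(F)F)cc(C(F)(F)F)c2)[C@H](c2ccccc2)[C@@H](c2ccccc2)N1S(=O)(=O)c1cc(C(F)(F)F)cc(C(F)(F)F)c1)OC/C=C(\C)CCOCc1ccc(OC)cc1 | intermediate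
13 | (2R,3S)-2-(3-{[tert-butyl(dimethyl)silyl]oxy}prop-1-en-2-yl)-3-ethenyl-5-[(4-methoxybenzyl)oxy]-3-methylpentanoic acid | C=C[C@](C)(CCOCc1ccc(OC)cc1)[C@H](C(=C)CO[Si](C)(C)C(C)(C)C)C(=O)O | intermediate
14 | 2-(bromomethyl)prop-2-enoic acid | C=C(CBr)C(=O)O | starting material
15 | tert-butyl 2-(bromomethyl)prop-2-enoate | C=C(CBr)C(=O)OC(C)(C)C | intermediate
16 | tert-butyl 2-[(4,4,5,5-tetramethyl-1,3,2-dioxaborolan-2-yl)methyl]prop-2-enoate (fragment C) | C=C(CB1OC(C)(C)C(C)(C)O1)C(=O)OC(C)(C)C | intermediate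
17 | (2R,3S)-2-(3-{[tert-butyl(dimethyl)silyl]oxy}prop-1-en-2-yl)-3-ethenyl-5-[(4-methoxybenzyl)oxy]-3-methylpentanoyl fluoride | C=C[C@](C)(CCOCc1ccc(OC)cc1)[C@H](C(=C)CO[Si](C)(C)C(C)(C)C)C(F)=O | intermediate
18 | tert-butyl (5R,6S)-5-(3-{[tert-butyl(dimethyl)silyl]oxy}prop-1-en-2-yl)-6-ethenyl-8-[(4-methoxybenzyl)oxy]-6-methyl-2-methylidene-4-oxooctanoate | C=C[C@](C)(CCOCc1ccc(OC)cc1)[C@H](C(=C)CO[Si](C)(C)C(C)(C)C)C(=O)CC(=C)C(=O)OC(C)(C)C | intermediate
19 | tert-butyl (5R,6S)-5-(3-{[tert-butyl(dimethyl)silyl]oxy}prop-1-en-2-yl)-6-ethenyl-8-hydroxy-6-methyl-2-methylidene-4-oxooctanoate | C=C[C@](C)(CCO)[C@H](C(=C)CO[Si](C)(C)C(C)(C)C)C(=O)CC(=C)C(=O)OC(C)(C)C | intermediate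
20 | tert-butyl (5R,6S)-5-(3-{[tert-butyl(dimethyl)silyl]oxy}prop-1-en-2-yl)-6-ethenyl-6-methyl-2-methylidene-4,8-dioxooctanoate | C=C[C@](C)(CC=O)[C@H](C(=C)CO[Si](C)(C)C(C)(C)C)C(=O)CC(=C)C(=O)OC(C)(C)C | intermediate
21 | tert-butyl 2-[(1R,3R,4S,6S)-3-(3-{[tert-butyl(dimethyl)silyl]oxy}prop-1-en-2-yl)-4-ethenyl-6-hydroxy-4-methyl-2-oxocyclohexyl]prop-2-enoate | C=C[C@]1(C)C[C@H](O)[C@@H](C(=C)C(=O)OC(C)(C)C)C(=O)[C@H]1C(=C)CO[Si](C)(C)C(C)(C)C | intermediate
22 | tert-butyl 2-[(1R,2S,3R,4S,6S)-3-(3-{[tert-butyl(dimethyl)silyl]oxy}prop-1-en-2-yl)-4-ethenyl-2,6-dihydroxy-4-methylcyclohexyl]prop-2-enoate | C=C[C@]1(C)C[C@H](O)[C@@H](C(=C)C(=O)OC(C)(C)C)[C@@H](O)[C@H]1C(=C)CO[Si](C)(C)C(C)(C)C | intermediate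
23 | methyl (2R)-3-hydroxy-2-methylpropanoate | C[C@H](CO)C(=O)OC | starting material
24 | methyl (2R)-3-{[tert-butyl(dimethyl)silyl]oxy}-2-methylpropanoate | C[C@H](CO[Si](C)(C)C(C)(C)C)C(=O)OC | intermediate
25 | (2R)-3-{[tert-butyl(dimethyl)silyl]oxy}-2-methylpropanoic acid (fragment D) | C[C@H](CO[Si](C)(C)C(C)(C)C)C(=O)O | intermediate
26 | (2R)-3-{[tert-butyl(dimethyl)silyl]oxy}-2-methylpropanoic 2,4,6-trichlorobenzoic anhydride | C[C@H](CO[Si](C)(C)C(C)(C)C)C(=O)OC(=O)c1c(Cl)cc(Cl)cc1Cl | intermediate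
27 | tert-butyl 2-[(1S,2S,3R,4S,6S)-3-(3-{[tert-butyl(dimethyl)silyl]oxy}prop-1-en-2-yl)-6-{[(2R)-3-{[tert-butyl(dimethyl)silyl]oxy}-2-methylpropanoyl]oxy}-4-ethenyl-2-hydroxy-4-methylcyclohexyl]prop-2-enoate | C=C[C@]1(C)C[C@H](OC(=O)[C@H](C)CO[Si](C)(C)C(C)(C)C)[C@@H](C(=C)C(=O)OC(C)(C)C)[C@@H](O)[C@H]1C(=C)CO[Si](C)(C)C(C)(C)C | intermediate
28 | trimethylsilyl 2-[(1R,2S,3R,4S,6S)-3-(3-{[tert-butyl(dimethyl)silyl]oxy}prop-1-en-2-yl)-6-{[(2R)-3-{[tert-butyl(dimethyl)silyl]oxy}-2-methylpropanoyl]oxy}-4-ethenyl-4-methyl-2-[(trimethylsilyl)oxy]cyclohexyl]prop-2-enoate | C=C[C@]1(C)C[C@H](OC(=O)[C@H](C)CO[Si](C)(C)C(C)(C)C)[C@@H](C(=C)C(=O)O[Si](C)(C)C)[C@@H](O[Si](C)(C)C)[C@H]1C(=C)CO[Si](C)(C)C(C)(C)C | intermediate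
29 | 2-[(1S,2S,3R,4S,6S)-4-ethenyl-2-hydroxy-6-{[(2R)-3-hydroxy-2-methylpropanoyl]oxy}-3-(3-hydroxyprop-1-en-2-yl)-4-methylcyclohexyl]prop-2-enoic acid (CNP0462645.4) | C=C[C@]1(C)C[C@H](OC(=O)[C@H](C)CO)[C@@H](C(=C)C(=O)O)[C@@H](O)[C@H]1C(=C)CO | target

**Totals**
Total step count: 17.
Longest linear sequence: 11 steps (1, 2, 5, 6, 9, 10, 11, 12, 13, 16, 17; the branch through steps 3 and 4 is equally long). Side branches are steps 7–8 (fragment C) and 14–15 (fragment D).

**Three steps most likely to fail, each with a fallback**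

Step 9 (the proposed new coupling). The hindered α-branched acyl fluoride may add slowly to palladium, or the acylpalladium may lose CO. The fallback sets out from acid 13 and returns at ketone 18 by known carbonyl chemistry. LiAlH4 (THF, 0 °C) reduces 13 to (2R,3S)-2-(3-{[tert-butyl(dimethyl)silyl]oxy}prop-1-en-2-yl)-3-ethenyl-5-[(4-methoxybenzyl)oxy]-3-methylpentan-1-ol F5. Dess–Martin periodinane gives the corresponding pentanal F6, which is used at once because it is a β,γ-unsaturated aldehyde. Indium powder and bromide 15 in THF–H2O (Barbier allylation) give the homoallylic alcohol tert-butyl (5R,6S)-5-(3-{[tert-butyl(dimethyl)silyl]oxy}prop-1-en-2-yl)-6-ethenyl-4-hydroxy-8-[(4-methoxybenzyl)oxy]-6-methyl-2-methylideneoctanoate F7 as both C4 epimers; the tert-butyl ester keeps it from lactonising. A second Dess–Martin oxidation converges both epimers on 18.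

Step 12 (aldol ring closure). The base may dehydrate the ketol, move the deconjugated alkenes into conjugation, or epimerise C5 before closure. The fallback sets out from keto-aldehyde 20 and returns at ketol 21 by a one-pot enol silane formation and intramolecular Mukaiyama aldol, which avoids free base and is irreversible. TMSOTf and iPr2NEt in CH2Cl2 at −78 °C convert 20 into the trimethylsilyl dienol ether F8, which closes onto the silyl-triflate-activated aldehyde with the C8 oxygen equatorial (away from the axial C10 methyl) to give the β-silyloxy ketone F9. Aqueous citric acid removes the silyl ether and gives 21.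

Step 6 (enantioselective Ireland–Claisen). The boron bromide may enolise this β,γ-unsaturated ester with poor geometry control, attack the ether groups, or give low ee. The fallback sets out from ester 11 and returns at acid 13 by the classical lithium/silicon protocol followed by resolution. LiN(iPr)2 (LDA) in THF at −78 °C, then Me3SiCl/Et3N and warming to rt, give the (E)-O-trimethylsilyl ketene acetal F1, which rearranges through the same chair to the racemic trimethylsilyl ester F2. Work-up hydrolyses this to the racemic acid, that is 13 together with its (2S,3R)-enantiomer F3, with the same 2,3-relative configuration. Crystallisation of the 1-phenylethylammonium salt F4 (one antipode of the amine, chosen to deposit the (2R,3S) acid) and acidification give 13.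

**Further compounds**
F1 | step 6 | (E)-O-trimethylsilyl ketene acetal of 11 | C=C(CO[Si](C)(C)C(C)(C)C)/C=C(/O[Si](C)(C)C)OC/C=C(\C)CCOCc1ccc(OC)cc1
F2 | step 6 | racemic trimethylsilyl ester of 13 (one enantiomer drawn) | C=C[C@](C)(CCOCc1ccc(OC)cc1)[C@H](C(=C)CO[Si](C)(C)C(C)(C)C)C(=O)O[Si](C)(C)C
F3 | step 6 | (2S,3R)-2-(3-{[tert-butyl(dimethyl)silyl]oxy}prop-1-en-2-yl)-3-ethenyl-5-[(4-methoxybenzyl)oxy]-3-methylpentanoic acid (enantiomer of 13) | C=C[C@@](C)(CCOCc1ccc(OC)cc1)[C@@H](C(=C)CO[Si](C)(C)C(C)(C)C)C(=O)O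
F4 | step 6 | 1-phenylethylammonium salt of 13 (amine stereochemistry not shown) | C=C[C@](C)(CCOCc1ccc(OC)cc1)[C@H](C(=C)CO[Si](C)(C)C(C)(C)C)C(=O)[O-].CC([NH3+])c1ccccc1
F5 | step 9 | (2R,3S)-2-(3-{[tert-butyl(dimethyl)silyl]oxy}prop-1-en-2-yl)-3-ethenyl-5-[(4-methoxybenzyl)oxy]-3-methylpentan-1-ol | C=C[C@](C)(CCOCc1ccc(OC)cc1)[C@H](C(=C)CO[Si](C)(C)C(C)(C)C)CO
F6 | step 9 | (2R,3S)-2-(3-{[tert-butyl(dimethyl)silyl]oxy}prop-1-en-2-yl)-3-ethenyl-5-[(4-methoxybenzyl)oxy]-3-methylpentanal | C=C[C@](C)(CCOCc1ccc(OC)cc1)[C@H](C(=C)CO[Si](C)(C)C(C)(C)C)C=O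
F7 | step 9 | tert-butyl (5R,6S)-5-(3-{[tert-butyl(dimethyl)silyl]oxy}prop-1-en-2-yl)-6-ethenyl-4-hydroxy-8-[(4-methoxybenzyl)oxy]-6-methyl-2-methylideneoctanoate (both C4 epimers) | C=C[C@](C)(CCOCc1ccc(OC)cc1)[C@H](C(=C)CO[Si](C)(C)C(C)(C)C)C(O)CC(=C)C(=O)OC(C)(C)C
F8 | step 12 | trimethylsilyl dienol ether of 20 (C6–O silylated, C6=C7) | C=C[C@](C)(CC=O)[C@H](C(=C)CO[Si](C)(C)C(C)(C)C)C(O[Si](C)(C)C)=CC(=C)C(=O)OC(C)(C)C
F9 | step 12 | O-trimethylsilyl ether of 21 at the C8 oxygen | C=C[C@]1(C)C[C@H](O[Si](C)(C)C)[C@@H](C(=C)C(=O)OC(C)(C)C)C(=O)[C@H]1C(=C)CO[Si](C)(C)C(C)(C)C
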